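All runs were generated by integration on assumed constants.

The constants were unknown when the meeting sat, so it worked from the two earlier runs.

| setting | east | north-east | violet | green |
|---|---|---|---|---|
| substrate | 0.18 M | 0.45 M | 0.30 M | 0.15 M |
| temperature | 65 °C | 78 °C | 85 °C | 70 °C |
| remark | run made earlier | run made earlier |  |  |
| time |  |  | 3.0 h | 3.0 h |

| run | time / min | ring / % | substrate / % |
|---|---|---|---|
| east | 25.0 | 4.7 | 84.9 |
| east | 50.0 | 9.7 | 72.2 |
| east | 80.0 | 13.3 | 61.0 |
| east | 90.0 | 15.8 | 55.8 |
| east | 120 | 16.9 | 50.2 |
| north-east | 12.0 | 9.1 | 65.3 |
| north-east | 30.0 | 17.8 | 40.4 |
| north-east | 60.0 | 26.9 | 23.2 |
| north-east | 90.0 | 32.1 | 13.1 |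
| north-east | 120 | 34.4 | 8.5 |

(standard deviation of a reading: 1 percentage point)

- a species is counted by the substrate in it: one open dimer counts as two
- a species is counted by the substrate in it: one open trimer counts as three
- amounts and yields of ring count crystals too
- given per volume of solution although it is solid: crystals
- steps under discussion: 2 substrate -> open dimer; crystals <-> ring; substrate -> ring; substrate + open dimer -> open trimer; ring -> over-reaction product

- which one finishes higher in amount of ring, in percent of the substrate charged ("neither" within 2 percentage points) (violet / green / neither)
- amount of ring at the end, in percent of the substrate charged, violet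
- amount of ring at the end, in percent of the substrate charged, green

The analyst argued that ring forms first-order in substrate and open dimer at second order, so the ratio of the two rates is a concentration over the substrate concentration, and that concentration can be frozen through a run. She took each run's last reading: ring, over the rest of the substrate lost, times the mean substrate concentration. This reads 0.0694 M in the east run and 0.147 M in the north-east run, both carrying the scatter of the readings.

The secretary stepped these geometrically in temperature to 0.220 M for violet and 0.0927 M for green. This is the crossover concentration, the substrate concentration at which the two steps take substrate equally; divided by the substrate concentration, it is the selectivity factor. Integrated to full conversion, ring made over charge = (crossover / charge) × ln(1 + charge / crossover). The secretary's own figures are 63.1% for violet and 59.5% for green, the first higher.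

The chair noted that these count ring made, not ring left, and that green need not finish: the east run, cooler than green, still read 50.2% substrate at 120 min. The secretary committed to violet, below its figure by what over-reaction takes.

The forecast, from the same runs, said violet, with 44% for violet and 35% for green; it read the substrate's apparent first-order constant as one that “falls with conversion, especially in the concentrated run”, which it took to point to a higher-order loss. Its figures are ring left, the secretary's ring made, so they are different quantities.

The flask gives violet: 47.4% in violet against 36.0% in green. At 3.00 h, violet's dissolved ring was being made at 0.994 of the rate it was used, each step taken net and going into its other forms counted as use. The crossover figure of 63.1% for ring made stands beside violet's 47.4% of ring plus 12.2% of over-reaction product, together 59.6%.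

    2 substrate → open dimer (k = 1.20 M⁻¹ h⁻¹, Ea = 64.0 kJ mol⁻¹)
    crystals ⇌ ring, rate k2*(cs2 - [ring]) while solid is left; crystals form when [ring] > cs2 (solubility = 0.110 M, k = 51.0 h⁻¹)
    substrate → ring (k = 0.240 h⁻¹, Ea = 116 kJ mol⁻¹)
    substrate + open dimer → open trimer (k = 0.830 M⁻¹ h⁻¹, Ea = 66.0 kJ mol⁻¹)
    ring → over-reaction product (k = 0.0250 h⁻¹, Ea = 106 kJ mol⁻¹)
    (constants at 70 °C)

Violet's crossover on a neighbour flask, violet with 0.12 M of substrate and all else held, gives ring made of 79.8%. The computed flask holds 58.6% of ring and 18.9% of over-reaction product, together 77.5%.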